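**Plan**
- Retrosynthesis: the C2–Br bond is cut back to a C2 carboxylic acid, then the C3–S bond, then N1–C7a of the pyrrole ring (vinyl nitrene closure), then the C2=C3 bond (condensation) and the C3–C3a bond (aryl–CHO).
- Forward: the benzene ring arrives with its three bromines in 1,2,3-tribromobenzene, gains one carbon from DMF and the C2/N1 unit from ethyl azidoacetate; the pyrrole ring is the only ring formed, in step 3.
- Enabling feature: C7 is the only benzenoid C–H of the target and C4 carries bromine, so the 2,3,4-tribromophenyl ring presents the side-chain nitrogen with exactly one ortho C–H, the future C7a.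
- The C2 ester activates the condensation, survives the thermolysis, and is finally exchanged for bromine by ipso-bromodecarboxylation after C3 sulfenylation.
- Stereochemistry: the target has no stereocentre; the only stereo-element is the Z alkene of the azidoacrylate, set in the condensation and consumed in the ring closure.

Key step: step 3

Remark: either alkene isomer of the azidoacrylate would lose dinitrogen to the same azirine, so the Z geometry drawn is the expected outcome and not a requirement.

**Step 1**
Reactants: 1 1,2,3-tribromobenzene; 2 N,N-dimethylformamide
Product: 4 2,3,4-tribromobenzaldehyde, via 2,3,4-tribromophenyllithium 3 (not isolated)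
Conditions: LiN(iPr)2 (LDA, commercial solution, 1.1 equiv), THF, −78 °C, 1 added slowly to the base, 30 min; then DMF (2 equiv), −78 → 0 °C; aq. HCl
Reagents that add atoms: N,N-dimethylformamide, CN(C)C=O
Why: Deprotonative ortho-lithiation next to bromine (C4–H, flanking the bromine array, is the most acidic site) followed by Bouveault-type formylation is a standard protocol for oligobromobenzenes, and holding the kinetic aryllithium at −78 °C should forestall halogen migration and loss of LiBr.

**Step 2**
Reactants: 4 2,3,4-tribromobenzaldehyde; 5 ethyl azidoacetate
Product: 6 ethyl (Z)-2-azido-3-(2,3,4-tribromophenyl)prop-2-enoate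
Conditions: NaOEt (4 equiv), 5 (4 equiv), EtOH (THF co-solvent if 4 is poorly soluble), −10 → 5 °C; poured onto ice-water, filtered (azide: shielded, kept cold and out of light)
Reagents that add atoms: ethyl azidoacetate, CCOC(=O)CN=[N+]=[N-]
Why: Knoevenagel-type aldol–dehydration of the azidoacetate enolate with a non-enolisable, electron-poor aldehyde (first stage of the Hemetsberger–Knittel sequence) should give the Z alkene with aryl trans to the ester, and excess azidoacetate at low temperature offsets its base-induced decomposition.

**Step 3**
Reactants: 6 ethyl (Z)-2-azido-3-(2,3,4-tribromophenyl)prop-2-enoate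
Product: 8 ethyl 4,5,6-tribromo-1H-indole-2-carboxylate, via 2H-azirine ester 7 (not isolated)
Conditions: xylenes, reflux (ca. 140 °C), N2, dilute solution of 6 added dropwise, then 1–2 h
Reagents that add atoms: none
Why: Heating expels dinitrogen from the vinyl azide to give 2H-azirine 7, which opens reversibly to the singlet vinyl nitrene. The nitrogen then bonds to the single free ortho carbon of the aryl ring in a five-centre, 6π-electron (1,5-) electrocyclization that forms N1–C7a and closes the five-membered pyrrole ring, and a 1,5-hydrogen shift from C7a to N1 restores aromaticity. This is the Hemetsberger–Knittel indole synthesis, established for ortho-halogenated 2-azidocinnamates, which give 4-haloindole-2-carboxylates. No stereocentre is created, and the alkene geometry of 6 is erased in the azirine. The step needs regioselective C–N bond formation, which is secured because the other ortho carbon carries bromine and only the C6–H of the aryl ring (the future C7a) can accept nitrogen. The neutral, metal-free conditions should leave all three C–Br bonds and the ester untouched, and dilution suppresses intermolecular nitrene reactions.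

**Step 4**
Reactants: 8 ethyl 4,5,6-tribromo-1H-indole-2-carboxylate; 9 dimethyl disulfide
Product: 10 ethyl 4,5,6-tribromo-3-(methylsulfanyl)-1H-indole-2-carboxylate
Conditions: MeSSMe (0.6 equiv), SO2Cl2 (0.6 equiv), CH2Cl2, −20 °C, 30 min (gives MeSCl in the flask); then 8 in DMF, 0 °C → rt
Reagents that add atoms: dimethyl disulfide, CSSC
Why: Chlorinolysis of the disulfide by sulfuryl chloride gives methanesulfenyl chloride, and electrophilic aromatic sulfenylation of indole-2-carboxylates with sulfenyl chlorides is a standard reaction that should occur at C3, the only nucleophilic carbon left (C2 is blocked by the ester and the benzene ring is deactivated by three bromines).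

**Step 5**
Reactants: 10 ethyl 4,5,6-tribromo-3-(methylsulfanyl)-1H-indole-2-carboxylate
Product: 11 4,5,6-tribromo-3-(methylsulfanyl)-1H-indole-2-carboxylic acid
Conditions: LiOH·H2O (4 equiv), THF/MeOH/H2O, 50 °C; then 1 M HCl to pH 2
Reagents that add atoms: lithium hydroxide monohydrate, O.[Li+].[OH-]
Why: Saponification of the ethyl ester by acyl–oxygen cleavage with hydroxide, conditions to which the aryl bromides and the thioether are inert.

**Step 6**
Reactants: 11 4,5,6-tribromo-3-(methylsulfanyl)-1H-indole-2-carboxylic acid
Product: 12 2,4,5,6-tetrabromo-3-(methylsulfanyl)-1H-indole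
Conditions: NBS (1.05 equiv), dry DMF, 0 °C → rt, dark
Reagents that add atoms: N-bromosuccinimide, O=C1CCC(=O)N1Br
Why: Ipso-bromodecarboxylation (Hunsdiecker-type halodecarboxylation of an electron-rich heteroaromatic acid) is known for indole-2- and pyrrole-2-carboxylic acids with N-halosuccinimides: electrophilic bromine adds at the carboxyl-bearing C2 and loss of carbon dioxide rearomatises, with one equivalent of reagent under anhydrous conditions limiting oxidation at sulfur.

**Compound list**
1 | 1,2,3-tribromobenzene | Brc1cccc(Br)c1Br | starting material
2 | N,N-dimethylformamide | CN(C)C=O | starting material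
3 | 2,3,4-tribromophenyllithium | [Li]c1ccc(Br)c(Br)c1Br | intermediate
4 | 2,3,4-tribromobenzaldehyde | O=Cc1ccc(Br)c(Br)c1Br | intermediate
5 | ethyl azidoacetate | CCOC(=O)CN=[N+]=[N-] | starting material
6 | ethyl (Z)-2-azido-3-(2,3,4-tribromophenyl)prop-2-enoate | CCOC(=O)/C(N=[N+]=[N-])=C/c1ccc(Br)c(Br)c1Br | intermediate
7 | ethyl 2-(2,3,4-tribromophenyl)-2H-azirine-3-carboxylate (racemic) | CCOC(=O)C1=NC1c1ccc(Br)c(Br)c1Br | intermediate
8 | ethyl 4,5,6-tribromo-1H-indole-2-carboxylate | CCOC(=O)c1cc2c(Br)c(Br)c(Br)cc2[nH]1 | intermediate
9 | dimethyl disulfide | CSSC | starting material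
10 | ethyl 4,5,6-tribromo-3-(methylsulfanyl)-1H-indole-2-carboxylate | CCOC(=O)c1[nH]c2cc(Br)c(Br)c(Br)c2c1SC | intermediate
11 | 4,5,6-tribromo-3-(methylsulfanyl)-1H-indole-2-carboxylic acid | OC(=O)c1[nH]c2cc(Br)c(Br)c(Br)c2c1SC | intermediate
12 | 2,4,5,6-tetrabromo-3-(methylsulfanyl)-1H-indole | CSc1c(Br)[nH]c2cc(Br)c(Br)c(Br)c12 | target

Total step count: 6. Longest linear sequence: 6 steps (1 → 4 → 6 → 8 → 10 → 11 → 12).

**Steps most likely to fail**

Step 1. The ortho-bromo aryllithium may undergo halogen migration (halogen dance towards a lithium flanked by two bromines) or lose LiBr to an aryne before it is trapped. The fallback places the metal by halogen–metal exchange instead of deprotonation and sets out from 1. Electrophilic iodination (N-iodosuccinimide, CF3SO3H, CH2Cl2, 0 °C → rt) should occur at C4, the position ortho to one bromine and para to another, to give 1,2,3-tribromo-4-iodobenzene F1. Selective iodine–magnesium exchange with iPrMgCl·LiCl in THF at −40 °C should give (2,3,4-tribromophenyl)magnesium chloride F2, an arylmagnesium that does not take part in halogen migration. Quenching with DMF 2 and acidic work-up returns to the route at aldehyde 4.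

Step 6. Attack of the brominating agent at sulfur, or slow ipso substitution at the carboxyl-bearing carbon, may erode the bromodecarboxylation. The fallback separates the two events and sets out from 11. Protodecarboxylation (Ag2CO3 10 mol %, AcOH 5 mol %, DMSO, 120 °C) should give 4,5,6-tribromo-3-(methylsulfanyl)-1H-indole F3. Bromination of its free C2–H with NBS in CH2Cl2 at −20 °C, a fast electrophilic substitution of 3-sulfanylindoles, then arrives at target 12.

Step 4. Conversion at the electron-poor, peri-hindered C3 of the ester may be incomplete, or sulfenylation may compete at nitrogen. The fallback strengthens the nucleophile instead of the electrophile and sets out from 8. Saponification (LiOH·H2O, THF/H2O, 50 °C; HCl) should give 4,5,6-tribromo-1H-indole-2-carboxylic acid F4. Double deprotonation with NaH in DMF and reaction of the resulting indolyl dianion with dimethyl disulfide 9 at 50 °C should sulfenylate C3 and deliver acid 11 directly, where the route is rejoined.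

**Further compounds**
F1 | step 1 | 1,2,3-tribromo-4-iodobenzene | Ic1ccc(Br)c(Br)c1Br
F2 | step 1 | (2,3,4-tribromophenyl)magnesium chloride | Cl[Mg]c1ccc(Br)c(Br)c1Br
F3 | step 6 | 4,5,6-tribromo-3-(methylsulfanyl)-1H-indole | CSc1c[nH]c2cc(Br)c(Br)c(Br)c12
F4 | step 4 | 4,5,6-tribromo-1H-indole-2-carboxylic acid | OC(=O)c1cc2c(Br)c(Br)c(Br)cc2[nH]1
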